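The readings were generated by integration for substances that don't exist.

Our flask cannot take up its whole charge of free monomer unless each initiator charged puts on average 100 monomer units into chains, for that is the ratio at a loading of 1 mol%. So we turn the question round and ask how many units one initiator charged delivered on average in the earlier runs.

| setting | midnight | summer | dawn | flask |
|---|---|---|---|---|
| free monomer | 20 mM (fed, over 80 min) | 20 mM (fed, over 80 min) | 30 mM (fed, over 80 min) | 20 mM (fed, over 80 min) |
| transfer agent | 2 mM | 2 mM | 2 mM | 2.00 mM |
| initiator | 0.5 mol% | 0.75 mol% | 1 mol% | 1 mol% |
| remark | run made earlier; the fed solution adds 0.10 times the starting volume | run made earlier; the fed solution adds 0.10 times the starting volume | run made earlier; the fed solution adds 0.10 times the starting volume | the fed solution adds 0.10 times the starting volume |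
| time |  |  |  | 10 h |

| run | time / h | monomer in chains / % | free monomer / % |
|---|---|---|---|
| midnight | 0.667 | 3 | 48 |
| midnight | 1.33 | 16 | 86 |
| midnight | 2.50 | 18 | 79 |
| midnight | 4.00 | 19 | 80 |
| midnight | 8.00 | 20 | 80 |
| summer | 0.667 | 5 | 44 |
| summer | 1.33 | 19 | 81 |
| summer | 2.50 | 27 | 75 |
| summer | 4.00 | 28 | 69 |
| summer | 8.00 | 24 | 72 |
| dawn | 1.50 | 34 | 67 |
| dawn | 3.00 | 39 | 63 |
| dawn | 5.00 | 36 | 62 |
| dawn | 6.00 | 34 | 62 |
| dawn | 8.00 | 36 | 62 |

(each reading ± 1.5 percentage points)

- every charge counts on the volume at the start, and the solution that is fed holds the whole dose
- the average divides the monomer in chains by the number of chains begun, living and dead together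
- the numbers in the tables scatter by 1.5 percentage points (one standard deviation)
- the earlier runs do not show the number of chains; that part of a forecast is a guess
- percentages count the whole charge, also what has not yet gone in

- average number of monomer units in a chain (chains begun, living or dead) at 10 h
- part of the free monomer that has reacted at 10 h

The earlier runs stall, as in a dead-end polymerization: at 8.00 h free monomer reads 80% in midnight, 72% in summer and 62% in dawn. At that time the monomer in chains per initiator charged reads 40.0, 32.0 and 36.0, with the scatter of 1.5 percentage points in the percentages behind them. Their mean is 36.0, and we call this ratio the yield per initiator, Y. Each run held 2 mM of transfer agent, as the flask does. Full conversion of the flask asks for 2.78 times this reading, so with this reading our own reckoning for the flask stops at 36.0% reacted. The runs do not show the number of chains, so we reckon no average.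

The forecast gives 35% reacted, slightly below ours, and 3.2 units per chain, a guess that begins “If the transfer agent is fully used”.

The flask gives an average of 46.8 units per chain and 31.7% reacted. At 10.0 h it still holds 93.2% of its transfer agent.

    free monomer + initiator → living end + monomer in chains (k = 210 M⁻¹ h⁻¹)
    2 initiator → spent initiator (k = 2400 M⁻¹ h⁻¹)
    living end + transfer agent → dead chain (kL = 2900 M⁻¹ h⁻¹)
    free monomer + living end → monomer in chains + living end, rate k4*[living end]*[free monomer] (k = 25000 M⁻¹ h⁻¹)

The yield per initiator of the flask comes to 31.7, less than the 100 that full conversion asks. The neighbour flask with 8.0 mM of transfer agent instead of 2.00 mM reacts 8.26% of its free monomer, so its yield per initiator is 8.26, a quarter of the flask's.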